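The earlier runs and the new flask were generated by integration with constants of no real substance; the scatter is artificial.

Early on, the two runs at 105 °C lie on about one line: east has 25% of target at 1.00 h and south 22% at 0.833 h, though south was charged 0.83 equiv of coupling partner and east 0.51 equiv.

the same everywhere: starting material 0.050 M; initiator 0.5 mol%

| run | coupling partner | temperature | remark | time |
|---|---|---|---|---|
| east | 0.51 equiv (fed, over 40 min) | 105 °C | run made earlier; the fed solution adds 0.10 times the starting volume |  |
| north-east | 0.70 equiv (fed, over 40 min) | 116 °C | run made earlier; the fed solution adds 0.10 times the starting volume |  |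
| south | 0.83 equiv (fed, over 40 min) | 105 °C | run made earlier; the fed solution adds 0.10 times the starting volume |  |
| teal | 1.00 equiv (fed, over 40 min) | 110 °C | the fed solution adds 0.10 times the starting volume | 4.0 h |
| blue | 0.500 equiv | 110 °C | everything together at the start, the whole solution of coupling partner included, so that from the start the volume is larger by 0.10 times the starting volume | 8.0 h |

| east: time / h | east: target / % | north-east: time / h | north-east: target / % | south: time / h | south: target / % |
|---|---|---|---|---|---|
| 0.333 | 8 | 0.333 | 15 | 0.833 | 22 |
| 0.667 | 14 | 1.00 | 38 | 1.50 | 34 |
| 1.00 | 25 | 2.00 | 63 | 2.50 | 50 |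
| 2.00 | 42 | 3.00 | 72 | 3.00 | 56 |
| 4.00 | 50 | 4.00 | 70 | 4.00 | 67 |

(scatter of a reading: 2 percentage points)

- charges are per starting volume, the dose included; the dosed solution carries all of it

* the winner by amount of target, in percent of the starting material charged; "neither" if no more than 2 percentage points parts them (teal / blue / neither)
* how much target is there at the end, in percent of the starting material charged: teal
* how much target is there at the end, in percent of the starting material charged: blue

So count turnovers. If each hour takes a fixed share of the starting material still there (first-order, or pseudo-first-order where something unseen holds steady), the part left is exp(−N), where N is the rate constant times the time: the lifetimes that have passed.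

South, still climbing at 4.00 h with 67%, reads 0.277 h⁻¹. North-east, still climbing at 2.00 h with 63%, reads 0.497 h⁻¹ at 116 °C. Going proportionally between the logarithms of these two readings, my own estimate for 110 °C is 0.361 h⁻¹, the turnovers per hour.

Late on, east rests near 50% and north-east near 70%, each close to its charge of coupling partner, so you also cap the count at that charge, the limiting reagent.

Teal gets 1.45 turnovers in 4.0 h, which reckons to 76.5%, and its 1.00 equiv stays above that. Blue gets 2.89 turnovers, which reckons to 94.4% uncapped, but its 0.500 equiv stops it at half of the starting material.

The forecast names teal as the winner, with 76% for teal and 50% for blue, holding that “the yield is simply capped by partner charged”.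

The flask gives teal as the winner, with 76.6% for teal and 50.0% for blue.

    initiator → 2 initiating radical (k = 1.86 × 10⁻⁵ s⁻¹, Ea = 127 kJ mol⁻¹)
    starting material + initiating radical → chain carrier (k = 36900 L mol⁻¹ s⁻¹, Ea = 14.0 kJ mol⁻¹)
    2 initiating radical → ended chains (k = 5.00 × 10⁸ L mol⁻¹ s⁻¹, Ea = 12.0 kJ mol⁻¹)
    coupling partner + chain carrier → target + initiating radical (k = 1.40 × 10⁵ L mol⁻¹ s⁻¹, Ea = 31.0 kJ mol⁻¹)
    (constants at 110 °C)

Teal's 76.6% comes to 1.45 turnovers against the 1.45 counted. At 0.361 h⁻¹, a reading of teal at 1.5 h counts 0.542 turnovers, or 41.9%, and that flask stands at 43.5%. Blue was counted 2.89 turnovers yet stands at 50.0% because of its 0.500 equiv of coupling partner, of which 0% is left at 8.00 h. Blue run with teal's equivalents of coupling partner holds 93.4% of target at its end, in percent of the starting material charged.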